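**Retrosynthetic overview**
1. The last operations are removal of three MOM ethers and one TES ether, preceded by a Negishi sp2–sp3 coupling. This coupling joins C8 of a (2S)-8-bromoflavanone to C1'' of the hydrated lavandulyl chain; the C2'' stereocentre comes from an Evans deconjugative prenylation.
2. C2 is set from the flavone oxidation level by catalyst-controlled asymmetric hydrogenation of C2=C3, followed by re-oxidation of C4.
3. Ring C is made in one operation from a 2-fluoroacetophenone (ring A) and a benzoate ester (ring B). A Claisen condensation forms C3–C2, and intramolecular SNAr by the diketone enolate oxygen forms O1–C8a.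
4. Enabling feature: in ring A, C8a is ortho to C4a (the carbon bearing the C4 carbonyl) and meta to both O5 and O7. O1–C8a=C4a–C4=O is therefore a vinylogous ester: oxygen displaces a fluorine on C8a with the charge held on O4, and neither ether oxygen pushes electrons onto C8a.
5. Ring order: rings A and B are bought as arenes; ring C is the only ring that is built.

Key step: step 5

Assumption: the sense of induction of the chiral ruthenium carbene catalyst on this 2'-substituted flavone is not known. The (R,R)-salt is written for the (2S) series, and the (S,S)-salt is used instead if a trial shows the opposite sense.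

Step 1
Reactants: 1 5-fluorobenzene-1,3-diol
Product: 2 1-(2-fluoro-4,6-dihydroxyphenyl)ethan-1-one
Conditions: AcOH, ZnCl2, 140 °C
Reagents that add atoms: acetic acid, CC(=O)O
Why: The Nencki-type Friedel–Crafts acylation takes place ortho to one hydroxyl and para to the other, next to fluorine and not between the two hydroxyls, as it does with orcinol.

Step 2
Reactants: 2 1-(2-fluoro-4,6-dihydroxyphenyl)ethan-1-one
Product: 3 1-[2-fluoro-4,6-bis(methoxymethoxy)phenyl]ethan-1-one
Conditions: MOMCl, NaH, DMF, 0 °C to rt
Reagents that add atoms: chloromethyl methyl ether, COCCl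
Why: In this Williamson-type O-alkylation NaH also frees the hydrogen-bonded 6-OH, and both phenols must be masked because a phenoxide on ring A would switch off the substitution of step 5.

Step 3
Reactants: 3 1-[2-fluoro-4,6-bis(methoxymethoxy)phenyl]ethan-1-one
Product: 4 1-[3-bromo-2-fluoro-4,6-bis(methoxymethoxy)phenyl]ethan-1-one
Conditions: NBS, MeCN, 0 °C to rt
Reagents that add atoms: N-bromosuccinimide, O=C1CCC(=O)N1Br
Why: Electrophilic aromatic bromination goes to C3, which is para to the 6-OMOM group, ortho to the 4-OMOM group and flanked only by the small fluorine, and not to C5, which is buttressed by two OMOM groups, as is usual for 5-substituted 1,3-dialkoxybenzenes.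

Step 4
Reactants: 5 methyl 4-hydroxy-2-methoxybenzoate
Product: 6 methyl 2-methoxy-4-(methoxymethoxy)benzoate
Conditions: MOMCl, i-Pr2NEt, CH2Cl2, 0 °C to rt
Reagents that add atoms: chloromethyl methyl ether, COCCl
Why: Standard MOM protection of the only free phenol gives a base-stable ester that carries the same protecting group as ring A.

Step 5
Reactants: 4 1-[3-bromo-2-fluoro-4,6-bis(methoxymethoxy)phenyl]ethan-1-one; 6 methyl 2-methoxy-4-(methoxymethoxy)benzoate
Product: 8 8-bromo-2-[2-methoxy-4-(methoxymethoxy)phenyl]-5,7-bis(methoxymethoxy)-4H-chromen-4-one, via diketone enolate 7 (not isolated)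
Conditions: KOt-Bu, THF, 0 °C to rt; then 18-crown-6, reflux
Reagents that add atoms: none
Why: KOt-Bu turns 4, the only enolisable partner, into its enolate, which adds to the ester carbonyl of 6 and expels methoxide (crossed Claisen condensation, C3–C2 formed), and deprotonation of the product to the potassium enolate of 7 pulls this equilibrium to one side. On heating with the crown ether, which loosens the potassium chelate, the enolate oxygen on C2 adds to C8a, the charge runs through C4a into the C4 carbonyl oxygen, and fluoride leaves (intramolecular SNAr by addition–elimination, O1–C8a formed), so that the stable 4-pyranone ring of 8 is reached irreversibly. The closest known reaction types are the Claisen synthesis of 1,3-diaryl-1,3-diketones and the transition-metal-free cyclisation of 1-(2-haloaryl)-1,3-diketones to flavones, here run in one flask. Ring C closes in the 6-endo-trig mode, since the C8a=C4a bond that is attacked lies inside the new ring. No stereocentre arises because C2 stays trigonal until step 6. The step needs C- instead of O-acylation, secured by the reversible ester condensation that ends in the most stable enolate, and attack at C8a–F instead of C5–OMOM or C8–Br, secured by fluorine as the best activator of the addition step, by the ortho carbonyl, and by the meta placing of O5 and O7, which keeps their lone pairs off C8a.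

Step 6
Reactants: 8 8-bromo-2-[2-methoxy-4-(methoxymethoxy)phenyl]-5,7-bis(methoxymethoxy)-4H-chromen-4-one
Product: 9 (2S,4S)-8-bromo-2-[2-methoxy-4-(methoxymethoxy)phenyl]-5,7-bis(methoxymethoxy)-3,4-dihydro-2H-chromen-4-ol (2,4-cis)
Conditions: H2 (100 bar), cat. Ru(cod)(2-methylallyl)2, cat. (R,R)-SINpEt·HBF4, cat. KOt-Bu, toluene, rt
Reagents that add atoms: none
Why: Asymmetric hydrogenation of flavones with a chiral ruthenium N-heterocyclic carbene catalyst is a known reaction type that sets C2 under catalyst control, the ketone is then reduced on the face that gives the 2,4-cis alcohol, and any flavanone left unreduced converges in step 7.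

Step 7
Reactants: 9 (2S,4S)-8-bromo-2-[2-methoxy-4-(methoxymethoxy)phenyl]-5,7-bis(methoxymethoxy)-3,4-dihydro-2H-chromen-4-ol
Product: 10 (2S)-8-bromo-2-[2-methoxy-4-(methoxymethoxy)phenyl]-5,7-bis(methoxymethoxy)-2,3-dihydro-4H-chromen-4-one
Conditions: Dess–Martin periodinane, NaHCO3, CH2Cl2, 0 °C to rt
Reagents that add atoms: none
Why: The buffered Dess–Martin oxidation restores the C4 ketone and deletes the auxiliary C4 centre without acid, which would ionise the electron-rich benzylic alcohol, and without an enolate, which would open ring C and scramble C2.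

Step 8
Reactants: 11 (4S)-4-benzyl-1,3-oxazolidin-2-one; 12 3-methylbut-2-enoyl chloride
Product: 13 (4S)-4-benzyl-3-(3-methylbut-2-enoyl)-1,3-oxazolidin-2-one
Conditions: n-BuLi, THF, −78 °C; then 12, −78 to 0 °C
Reagents that add atoms: none
Why: N-Acylation of the lithiated Evans oxazolidinone with an acid chloride is the standard way to load the auxiliary.

Step 9
Reactants: 13 (4S)-4-benzyl-3-(3-methylbut-2-enoyl)-1,3-oxazolidin-2-one; 14 1-bromo-3-methylbut-2-ene
Product: 15 (4S)-4-benzyl-3-[(2S)-5-methyl-2-(prop-1-en-2-yl)hex-4-enoyl]-1,3-oxazolidin-2-one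
Conditions: NaN(SiMe3)2, THF, −78 °C; then 14, −78 to −40 °C
Reagents that add atoms: none
Why: In this Evans asymmetric alkylation in its deconjugative form, γ-deprotonation gives the chelated Z-dienolate of 13, which is alkylated at the α-carbon on the face away from the benzyl group, so that the (2S) centre and the isopropenyl group arise together.

Step 10
Reactants: 15 (4S)-4-benzyl-3-[(2S)-5-methyl-2-(prop-1-en-2-yl)hex-4-enoyl]-1,3-oxazolidin-2-one
Product: 16 (4S)-4-benzyl-3-{(2S)-2-[(3,3-dimethyloxiran-2-yl)methyl]-3-methylbut-3-enoyl}-1,3-oxazolidin-2-one (both epimers at the oxirane carbon)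
Conditions: mCPBA (1 equiv), CH2Cl2, 0 °C
Reagents that add atoms: 3-chloroperoxybenzoic acid, O=C(OO)c1cccc(Cl)c1
Why: The Prilezhaev epoxidation picks the electron-richer trisubstituted alkene over the 1,1-disubstituted one next to the imide, and the new oxirane centre needs no control because it becomes a CH2 group in step 11.

Step 11
Reactants: 16 (4S)-4-benzyl-3-{(2S)-2-[(3,3-dimethyloxiran-2-yl)methyl]-3-methylbut-3-enoyl}-1,3-oxazolidin-2-one
Product: 17 (2S)-5-methyl-2-(prop-1-en-2-yl)hexane-1,5-diol
Conditions: LiAlH4, THF, 0 to 40 °C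
Reagents that add atoms: none
Why: The hydride reduction cleaves the imide to the primary alcohol with release of the auxiliary and opens the trisubstituted epoxide by SN2 attack at its less substituted carbon to give the tertiary alcohol, and the existing stereocentre takes no part.

Step 12
Reactants: 17 (2S)-5-methyl-2-(prop-1-en-2-yl)hexane-1,5-diol
Product: 18 (5S)-5-(iodomethyl)-2,6-dimethylhept-6-en-2-ol
Conditions: I2, PPh3, imidazole, CH2Cl2, 0 °C
Reagents that add atoms: iodine, [I][I]
Why: The Appel-type iodination works by SN2 displacement of an alkoxyphosphonium ion, which only the primary hydroxyl can undergo at this temperature.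

Step 13
Reactants: 18 (5S)-5-(iodomethyl)-2,6-dimethylhept-6-en-2-ol
Product: 19 triethyl{[(5S)-5-(iodomethyl)-2,6-dimethylhept-6-en-2-yl]oxy}silane
Conditions: TESOTf, 2,6-lutidine, CH2Cl2, −78 to 0 °C
Reagents that add atoms: triethylsilyl trifluoromethanesulfonate, CC[Si](CC)(CC)OS(=O)(=O)C(F)(F)F
Why: Silylation with the reactive triflate covers the hindered tertiary alcohol, whose proton would otherwise quench the organozinc reagent of step 14.

Step 14
Reactants: 19 triethyl{[(5S)-5-(iodomethyl)-2,6-dimethylhept-6-en-2-yl]oxy}silane; 10 (2S)-8-bromo-2-[2-methoxy-4-(methoxymethoxy)phenyl]-5,7-bis(methoxymethoxy)-2,3-dihydro-4H-chromen-4-one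
Product: 21 (2S)-2-[2-methoxy-4-(methoxymethoxy)phenyl]-5,7-bis(methoxymethoxy)-8-[(2R)-5-methyl-2-(prop-1-en-2-yl)-5-(triethylsilyloxy)hexyl]-2,3-dihydro-4H-chromen-4-one, via alkylzinc iodide 20 (not isolated)
Conditions: Zn, LiCl, THF, 40 °C; then 10, cat. Pd2(dba)3, cat. RuPhos, THF, 50 °C
Reagents that add atoms: none
Why: In this Negishi coupling zinc inserts into the primary C–I bond without touching the neighbouring stereocentre, the bulky electron-rich biarylphosphine favours oxidative addition into the hindered C8–Br bond and reductive elimination over β-hydride elimination, and the non-basic organozinc leaves the ketone and the base-labile C2 centre alone.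

Step 15
Reactants: 21 (2S)-2-[2-methoxy-4-(methoxymethoxy)phenyl]-5,7-bis(methoxymethoxy)-8-[(2R)-5-methyl-2-(prop-1-en-2-yl)-5-(triethylsilyloxy)hexyl]-2,3-dihydro-4H-chromen-4-one
Product: 22 (2S)-5,7-dihydroxy-2-(4-hydroxy-2-methoxyphenyl)-8-[(2R)-5-hydroxy-5-methyl-2-(prop-1-en-2-yl)hexyl]-2,3-dihydro-4H-chromen-4-one (CNP0137998.2)
Conditions: NaHSO4·SiO2, wet CH2Cl2, rt
Reagents that add atoms: none
Why: Heterogeneous, mildly acidic hydrolysis of phenolic MOM acetals and of the TES ether is chosen because stronger acid would add 7-OH to the isopropenyl group or ionise the tertiary alcohol, and base would epimerise C2 by opening ring C.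

**Compound list**
1 | 5-fluorobenzene-1,3-diol | Oc1cc(O)cc(F)c1 | starting material
2 | 1-(2-fluoro-4,6-dihydroxyphenyl)ethan-1-one | CC(=O)c1c(O)cc(O)cc1F | intermediate
3 | 1-[2-fluoro-4,6-bis(methoxymethoxy)phenyl]ethan-1-one | CC(=O)c1c(OCOC)cc(OCOC)cc1F | intermediate
4 | 1-[3-bromo-2-fluoro-4,6-bis(methoxymethoxy)phenyl]ethan-1-one | CC(=O)c1c(OCOC)cc(OCOC)c(Br)c1F | intermediate
5 | methyl 4-hydroxy-2-methoxybenzoate | COC(=O)c1ccc(O)cc1OC | starting material
6 | methyl 2-methoxy-4-(methoxymethoxy)benzoate | COCOc1ccc(C(=O)OC)c(OC)c1 | intermediate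
7 | 1-[3-bromo-2-fluoro-4,6-bis(methoxymethoxy)phenyl]-3-[2-methoxy-4-(methoxymethoxy)phenyl]propane-1,3-dione, present as its potassium enolate, not isolated | COCOc1ccc(C(=O)CC(=O)c2c(OCOC)cc(OCOC)c(Br)c2F)c(OC)c1 | intermediate
8 | 8-bromo-2-[2-methoxy-4-(methoxymethoxy)phenyl]-5,7-bis(methoxymethoxy)-4H-chromen-4-one | COCOc1ccc(C2=CC(=O)c3c(OCOC)cc(OCOC)c(Br)c3O2)c(OC)c1 | intermediate
9 | (2S,4S)-8-bromo-2-[2-methoxy-4-(methoxymethoxy)phenyl]-5,7-bis(methoxymethoxy)-3,4-dihydro-2H-chromen-4-ol | COCOc1cc(OCOC)c2c(c1Br)O[C@H](c1ccc(OCOC)cc1OC)C[C@@H]2O | intermediate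
10 | (2S)-8-bromo-2-[2-methoxy-4-(methoxymethoxy)phenyl]-5,7-bis(methoxymethoxy)-2,3-dihydro-4H-chromen-4-one | COCOc1cc(OCOC)c2c(c1Br)O[C@H](c1ccc(OCOC)cc1OC)CC2=O | intermediate
11 | (4S)-4-benzyl-1,3-oxazolidin-2-one | O=C1N[C@@H](Cc2ccccc2)CO1 | starting material
12 | 3-methylbut-2-enoyl chloride | CC(C)=CC(=O)Cl | starting material
13 | (4S)-4-benzyl-3-(3-methylbut-2-enoyl)-1,3-oxazolidin-2-one | CC(C)=CC(=O)N1[C@@H](Cc2ccccc2)COC1=O | intermediate
14 | 1-bromo-3-methylbut-2-ene | CC(C)=CCBr | starting material
15 | (4S)-4-benzyl-3-[(2S)-5-methyl-2-(prop-1-en-2-yl)hex-4-enoyl]-1,3-oxazolidin-2-one | C=C(C)[C@H](CC=C(C)C)C(=O)N1[C@@H](Cc2ccccc2)COC1=O | intermediate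
16 | (4S)-4-benzyl-3-{(2S)-2-[(3,3-dimethyloxiran-2-yl)methyl]-3-methylbut-3-enoyl}-1,3-oxazolidin-2-one, both epimers at the oxirane carbon | C=C(C)[C@H](CC1OC1(C)C)C(=O)N1[C@@H](Cc2ccccc2)COC1=O | intermediate
17 | (2S)-5-methyl-2-(prop-1-en-2-yl)hexane-1,5-diol | C=C(C)[C@H](CCC(C)(C)O)CO | intermediate
18 | (5S)-5-(iodomethyl)-2,6-dimethylhept-6-en-2-ol | IC[C@@H](CCC(C)(C)O)C(C)=C | intermediate
19 | triethyl{[(5S)-5-(iodomethyl)-2,6-dimethylhept-6-en-2-yl]oxy}silane | IC[C@@H](CCC(C)(C)O[Si](CC)(CC)CC)C(C)=C | intermediate
20 | [(2S)-5-methyl-2-(prop-1-en-2-yl)-5-(triethylsilyloxy)hexyl]zinc iodide, not isolated | I[Zn]C[C@@H](CCC(C)(C)O[Si](CC)(CC)CC)C(C)=C | intermediate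
21 | (2S)-2-[2-methoxy-4-(methoxymethoxy)phenyl]-5,7-bis(methoxymethoxy)-8-[(2R)-5-methyl-2-(prop-1-en-2-yl)-5-(triethylsilyloxy)hexyl]-2,3-dihydro-4H-chromen-4-one | C=C(C)[C@H](CCC(C)(C)O[Si](CC)(CC)CC)Cc1c(OCOC)cc(OCOC)c2c1O[C@H](c1ccc(OCOC)cc1OC)CC2=O | intermediate
22 | (2S)-5,7-dihydroxy-2-(4-hydroxy-2-methoxyphenyl)-8-[(2R)-5-hydroxy-5-methyl-2-(prop-1-en-2-yl)hexyl]-2,3-dihydro-4H-chromen-4-one | C=C(C)[C@H](CCC(C)(C)O)Cc1c(O)cc(O)c2c1O[C@H](c1ccc(O)cc1OC)CC2=O | target

**Step count and risks**
Total steps: 15. The longest linear sequence is 8 steps (steps 1, 2, 3, 5, 6, 7, 14, 15). The chain branch (steps 8 to 13, then 14 and 15) is equally long.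

The three steps most likely to fail:

First, step 6. What may go wrong:
- poor facial selectivity at C2 under the influence of the ortho-methoxy group of ring B;
- slow turnover on the electron-rich pyranone;
- hydrogenolytic loss of bromine from C8.

The fallback sets out from 8 and comes back at 10, so that 9 and step 7 drop out. It is an asymmetric conjugate reduction with a ligated copper hydride: Cu(OAc)2, DTBM-SEGPHOS in the enantiomer that gives 2S, (EtO)2MeSiH, toluene, rt. This reaction type is known on 2-substituted chromones and tolerates aryl bromides. Hydride is delivered to C2, and the silane traps the copper enolate as the diethoxy(methyl)silyl enol ether F1, which cannot open ring C. Citric acid in aqueous THF then releases 10.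

Second, step 14. What may go wrong:
- slow oxidative addition of zerovalent palladium into the electron-rich, doubly ortho-substituted C8–Br bond;
- β-hydride elimination of the alkylpalladium species through the C–H bond of the chain stereocentre, which would erode its configuration or drain the chain into a diene.

The fallback sets out from 19 and 10 and comes back at 21. It is a nickel-catalysed reductive cross-electrophile coupling: NiBr2(dme), 4,4'-di-tert-butyl-2,2'-bipyridine, Zn, NaI, DMA, rt to 40 °C. No organozinc reagent is preformed. The primary alkyl radical from 19 is captured by the arylnickel species from 10, and reductive elimination follows directly. This fallback makes no compound outside the list (none F0).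

Third, step 5. What may go wrong:
- sluggish condensation between the hindered enolate and the electron-rich, ortho-substituted ester;
- alkoxide attack at C–F or retro-Claisen cleavage taking over on heating.

The fallback sets out from 6 and 4 and comes back at 8, with 7 now isolated. Ester 6 is saponified (LiOH, aqueous THF) to 2-methoxy-4-(methoxymethoxy)benzoic acid F2. This acid is activated with 1,1'-carbonyldiimidazole to the acylimidazole F3. The lithium enolate of 4 (LiN(SiMe3)2, THF, −78 °C) is C-acylated kinetically with F3 to give 7. In a separate operation 7 is cyclised with K2CO3 in DMF at 80 °C, which is the known transition-metal-free O-arylation of 1-(2-haloaryl)-1,3-diketones.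

**Further compounds**
F1 | step 6 | (2S)-8-bromo-4-{[diethoxy(methyl)silyl]oxy}-2-[2-methoxy-4-(methoxymethoxy)phenyl]-5,7-bis(methoxymethoxy)-2H-chromene | COCOc1cc(OCOC)c2c(c1Br)O[C@H](c1ccc(OCOC)cc1OC)C=C2O[Si](C)(OCC)OCC
F0 | step 14 | none | none
F2 | step 5 | 2-methoxy-4-(methoxymethoxy)benzoic acid | COCOc1ccc(C(=O)O)c(OC)c1
F3 | step 5 | (1H-imidazol-1-yl)[2-methoxy-4-(methoxymethoxy)phenyl]methanone | COCOc1ccc(C(=O)n2ccnc2)c(OC)c1
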